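**Retrosynthetic overview**
1. Target 31 ← ester hydrolysis and desilylation ← C11–OH by conjugate borylation/oxidation of a cyclopent-2-enone (C9=O, C10=C11) ← cis-C5=C6 from the C5≡C6 alkyne.
2. The cyclopentane ring (the only ring) ← one flask from dichlorovinyl ether 17 and triflate 22: C7–C8 alkylation, [3,3] shift of an allyl alkynyl ether (C8–C12), then closure of the C9 ketene onto the C10 vinylsilane (C9–C10).
3. Enabling feature: in the 3-hydroxycyclopentanone ring, ketone C9 lies between C8 (carrying the α-chain) and the unsubstituted methylene C10, with C11–OH β to it. C8–C9(=O) thus maps onto a ketene and C10–C11–C12 onto an allyl unit whose free C10 terminus can be tied to the ketene oxygen and carry a traceless silyl stereocentre.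
4. 17 ← (R)-α-silyl allylic alcohol 13 ← acylsilane 12 ← aldehyde 8 ← sulfone-linchpin union of (R)-propylene oxide and (R)-2-(but-3-enyl)oxirane (sets C19 and C15).
5. 22 ← hex-5-ynoic acid + formaldehyde.

Key step: step 12

Remark: positions are given in prostanoid numbering (C1 carboxyl to C20 methyl). The target is read as (5Z,8R,11R,12R,15S,19R), i.e. 13,14-dihydro-19(R)-hydroxy-PGE2. The sense of the reduction in step 6 is assumed by analogy, with the silyl group acting as the large substituent. TBS = tert-butyldimethylsilyl.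

**Step 1**
Reactants: 1 methyl phenyl sulfone; 2 (R)-2-methyloxirane; 3 (R)-2-(but-3-en-1-yl)oxirane
Product: 5 (2R,6R)-4-(phenylsulfonyl)dec-9-ene-2,6-diol (C4 epimers), via lithium (R)-4-(phenylsulfonyl)butan-2-olate 4 (not isolated)
Conditions: n-BuLi (1.0 equiv), THF, −78 °C; 2, −78 → 20 °C; n-BuLi (1.1 equiv), −78 °C; 3, DMPU, −78 → 20 °C; aq. NH4Cl
Reagents that add atoms: none
Why: Twofold alkylation of the sulfone-stabilised carbanion opens each terminal epoxide at its CH2 terminus, so the C19 and C15 carbinol centres are taken unchanged from the two enantiopure epoxides, and the C17 sulfone centre is erased in step 2.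

**Step 2**
Reactants: 5 (2R,6R)-4-(phenylsulfonyl)dec-9-ene-2,6-diol
Product: 6 (2R,6S)-dec-9-ene-2,6-diol
Conditions: Na(Hg) 6 %, Na2HPO4, MeOH, −20 → 0 °C
Reagents that add atoms: none
Why: Reductive desulfonylation by electron transfer should cleave only the C–S bond and leave the terminal alkene and both carbinol centres untouched.

**Step 3**
Reactants: 6 (2R,6S)-dec-9-ene-2,6-diol
Product: 7 (5S,9R)-5,9-bis(TBS-oxy)dec-1-ene
Conditions: TBSCl, imidazole, DMF, 20 °C
Reagents that add atoms: tert-butyldimethylsilyl chloride CC(C)(C)[Si](C)(C)Cl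
Why: Standard silylation of both secondary alcohols gives ethers that tolerate organolithium, Lewis acid, hydrogenation and copper catalysis.

**Step 4**
Reactants: 7 (5S,9R)-5,9-bis(TBS-oxy)dec-1-ene
Product: 8 (4S,8R)-4,8-bis(TBS-oxy)nonanal
Conditions: O3, CH2Cl2, −78 °C; PPh3, −78 → 20 °C
Reagents that add atoms: ozone [O-][O+]=O
Why: Ozonolysis with reductive work-up cleaves the terminal alkene to the C12 aldehyde without affecting the silyl ethers.

**Step 5**
Reactants: 8 (4S,8R)-4,8-bis(TBS-oxy)nonanal; 9 acetyltrimethylsilane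
Product: 12 (2E,6S,10R)-6,10-bis(TBS-oxy)-1-(trimethylsilyl)undec-2-en-1-one, via lithium aldolate 10 (not isolated), via aldol mesylate 11 (not isolated)
Conditions: LiN(iPr)2, THF, −78 °C (enolate of 9); 8; MsCl, Et3N, −78 → 20 °C
Reagents that add atoms: none
Why: Aldol addition of the acylsilane lithium enolate, followed by mesylation and E1cB elimination, is an aldol condensation that should give the conjugated (E)-acylsilane.

**Step 6**
Reactants: 12 (2E,6S,10R)-6,10-bis(TBS-oxy)-1-(trimethylsilyl)undec-2-en-1-one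
Product: 13 (1R,2E,6S,10R)-6,10-bis(TBS-oxy)-1-(trimethylsilyl)undec-2-en-1-ol
Conditions: (−)-B-chlorodiisopinocampheylborane, THF, −25 °C; CH3CHO; aq. NaHCO3
Reagents that add atoms: none
Why: Reagent-controlled asymmetric 1,2-reduction of an acylsilane by the chiral chloroborane should set the C10 silylcarbinol as R, with the silyl group taking the place of the large substituent.

**Step 7**
Reactants: 13 (1R,2E,6S,10R)-6,10-bis(TBS-oxy)-1-(trimethylsilyl)undec-2-en-1-ol; 14 formic acid
Product: 15 (1R,2E,6S,10R)-6,10-bis(TBS-oxy)-1-(trimethylsilyl)undec-2-en-1-yl formate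
Conditions: DCC, DMAP (cat.), CH2Cl2, 0 °C
Reagents that add atoms: none
Why: Carbodiimide-mediated (Steglich) formylation proceeds without an alkoxide, so the α-silyl carbinol cannot undergo Brook rearrangement and C10 keeps its configuration.

**Step 8**
Reactants: 15 (1R,2E,6S,10R)-6,10-bis(TBS-oxy)-1-(trimethylsilyl)undec-2-en-1-yl formate; 16 tetrachloromethane
Product: 17 [(1R,2E,6S,10R)-1-(2,2-dichloroethenyloxy)-6,10-bis(TBS-oxy)undec-2-en-1-yl]trimethylsilane
Conditions: PPh3, CCl4, THF, 60 °C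
Reagents that add atoms: none
Why: Wittig-type dichloromethylenation of the reactive formate carbonyl by Ph3P=CCl2 (from PPh3/CCl4) gives the 2,2-dichlorovinyl ether under neutral conditions.

**Step 9**
Reactants: 18 hex-5-ynoic acid; 19 paraformaldehyde
Product: 20 7-hydroxyhept-5-ynoic acid
Conditions: EtMgBr (2.2 equiv), THF, 0 → 40 °C; (CH2O)n; aq. HCl
Reagents that add atoms: none
Why: The carboxylate/alkynyl Grignard dianion adds to formaldehyde only at the acetylide carbon, giving the propargylic alcohol.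

**Step 10**
Reactants: 20 7-hydroxyhept-5-ynoic acid
Product: 21 methyl 7-hydroxyhept-5-ynoate
Conditions: MeOH, H2SO4 (cat.), 20 °C
Reagents that add atoms: methanol CO
Why: Fischer esterification converts the acid into the methyl ester and leaves the propargylic alcohol free.

**Step 11**
Reactants: 21 methyl 7-hydroxyhept-5-ynoate
Product: 22 methyl 7-(trifluoromethylsulfonyloxy)hept-5-ynoate
Conditions: Tf2O, 2,6-di-tert-butyl-4-methylpyridine, CH2Cl2/pentane, −78 → −40 °C; cold filtration, solution used at once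
Reagents that add atoms: trifluoromethanesulfonic anhydride O=S(=O)(OS(=O)(=O)C(F)(F)F)C(F)(F)F
Why: Triflation of a primary propargylic alcohol with a hindered base gives an electrophile that alkylates lithium acetylides at −78 °C without additives.

**Step 12**
Reactants: 17 [(1R,2E,6S,10R)-1-(2,2-dichloroethenyloxy)-6,10-bis(TBS-oxy)undec-2-en-1-yl]trimethylsilane; 22 methyl 7-(trifluoromethylsulfonyloxy)hept-5-ynoate
Product: 26 methyl 7-[(1R,2S)-2-[(3S,7R)-3,7-bis(TBS-oxy)octyl]-5-oxocyclopent-3-en-1-yl]hept-5-ynoate, via lithium alkynyl ether 23 (not isolated), via allyl alkynyl ether 24 (not isolated), via allyl ketene 25 (not isolated)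
Conditions: 17, n-BuLi (2.0 equiv), Et2O, −78 °C; 22 (Et2O/pentane), −78 → −50 °C; CH2Cl2, EtAlCl2 (2.5 equiv), −78 → −20 °C; aq. NaHCO3; Et3N (cat.), CH2Cl2, 20 °C
Reagents that add atoms: none
Why: Proposed new method: n-BuLi converts the dichlorovinyl ether into lithium alkynyl ether 23 (elimination, then lithium–chlorine exchange), which is C-alkylated at −78 °C by triflate 22; the resulting allyl alkynyl ether 24 should undergo the low-temperature [3,3] sigmatropic shift typical of allyl 1-alkynyl ethers, forming C8–C12 and unveiling ketene 25, and EtAlCl2 then activates the ketene for attack of the silicon-bearing vinylsilane carbon C10 on the ketene carbon C9, the β-silyl cation at C11 collapsing by loss of the silyl group (C9–C10). The closest known reactions are the sigmatropic rearrangement of allyl alkynyl ethers to allyl ketenes with trapping in the same flask (including carbocyclisation in the benzyl series), Lewis acid-promoted ketene–alkene bond formation, and the intramolecular acylation of vinylsilanes to cyclopent-2-enones; new is their union and the use of a ketene as the acyl partner. The cyclopentenone closes 5-endo-trig with respect to the vinylsilane (ipso attack) and exo with respect to the ketene C=O, whose in-plane acceptor orbital is within reach of the tethered nucleophile. C12 is set by suprafacial chirality transfer from the (R)-silylcarbinol C10 through a chair-like array with the silyl group pseudo-equatorial and the (E)-C11=C12 alkene (C10 becomes sp2, so the controller is traceless), and C8 is set trans to C12 by protonation of the cross-conjugated dienolate and mild base equilibration. The step needs C-alkylation of 23 before its own rearrangement (secured by a triflate that reacts at −78 °C), ipso regiochemistry (secured by the β-silicon effect, which also fixes the enone as C10=C11), and the absence of a competing π-nucleophile (the α-chain carries an alkyne, not an alkene, at this stage).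

**Step 13**
Reactants: 26 methyl 7-[(1R,2S)-2-[(3S,7R)-3,7-bis(TBS-oxy)octyl]-5-oxocyclopent-3-en-1-yl]hept-5-ynoate
Product: 27 methyl (5Z)-7-[(1R,2S)-2-[(3S,7R)-3,7-bis(TBS-oxy)octyl]-5-oxocyclopent-3-en-1-yl]hept-5-enoate
Conditions: H2 (1 atm), Pd/CaCO3 poisoned with Pb(OAc)2, quinoline, EtOAc/hexane, 0 °C, stopped after 1 equiv H2
Reagents that add atoms: none
Why: Lindlar semi-hydrogenation adds hydrogen syn to the alkyne, giving the (Z)-C5=C6 alkene, and the more weakly bound conjugated ring alkene should be spared.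

**Step 14**
Reactants: 27 methyl (5Z)-7-[(1R,2S)-2-[(3S,7R)-3,7-bis(TBS-oxy)octyl]-5-oxocyclopent-3-en-1-yl]hept-5-enoate
Product: 29 methyl (5Z)-7-[(1R,2R,3R)-2-[(3S,7R)-3,7-bis(TBS-oxy)octyl]-3-hydroxy-5-oxocyclopentyl]hept-5-enoate, via C11 pinacol boronate 28 (not isolated)
Conditions: CuCl (5 mol %), bis(2-diphenylphosphinophenyl) ether (5 mol %), NaOtBu (10 mol %), B2pin2, MeOH (2 equiv), THF, 0 → 20 °C; then 30 % H2O2, aq. NaHCO3, 0 °C
Reagents that add atoms: hydrogen peroxide OO
Why: Copper-catalysed conjugate borylation should deliver boron to C11 on the face anti to the adjacent C12 chain, and stereoretentive oxidation of the C–B bond then gives the 11-hydroxyl trans to that chain, while C8 stays at its thermodynamic trans setting under the mild base.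

**Step 15**
Reactants: 29 methyl (5Z)-7-[(1R,2R,3R)-2-[(3S,7R)-3,7-bis(TBS-oxy)octyl]-3-hydroxy-5-oxocyclopentyl]hept-5-enoate
Product: 30 methyl (5Z)-7-[(1R,2R,3R)-3-hydroxy-2-[(3S,7R)-3,7-dihydroxyoctyl]-5-oxocyclopentyl]hept-5-enoate
Conditions: HF·pyridine, pyridine, THF, 0 → 20 °C
Reagents that add atoms: none
Why: Buffered fluoride-mediated desilylation removes both silyl ethers under weakly acidic conditions that the β-hydroxy ketone tolerates.

**Step 16**
Reactants: 30 methyl (5Z)-7-[(1R,2R,3R)-3-hydroxy-2-[(3S,7R)-3,7-dihydroxyoctyl]-5-oxocyclopentyl]hept-5-enoate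
Product: 31 (5Z)-7-[(1R,2R,3R)-3-hydroxy-2-[(3S,7R)-3,7-dihydroxyoctyl]-5-oxocyclopentyl]hept-5-enoic acid (target)
Conditions: porcine liver esterase, pH 7 phosphate buffer, acetone (cosolvent), 25 °C
Reagents that add atoms: water O
Why: Enzymatic ester hydrolysis at neutral pH frees the acid without the base-induced dehydration or C8 epimerisation of the β-hydroxy ketone.

**Compound list**
1 | methyl phenyl sulfone | CS(=O)(=O)c1ccccc1 | starting material
2 | (R)-2-methyloxirane | C[C@@H]1CO1 | starting material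
3 | (R)-2-(but-3-en-1-yl)oxirane | C=CCC[C@@H]1CO1 | starting material
4 | lithium (R)-4-(phenylsulfonyl)butan-2-olate | C[C@@H]([O-])CCS(=O)(=O)c1ccccc1.[Li+] | intermediate
5 | (2R,6R)-4-(phenylsulfonyl)dec-9-ene-2,6-diol, C4 epimers | C[C@@H](O)CC(C[C@H](O)CCC=C)S(=O)(=O)c1ccccc1 | intermediate
6 | (2R,6S)-dec-9-ene-2,6-diol | C[C@@H](O)CCC[C@H](O)CCC=C | intermediate
7 | (5S,9R)-5,9-bis(TBS-oxy)dec-1-ene | C[C@@H](O[Si](C)(C)C(C)(C)C)CCC[C@H](O[Si](C)(C)C(C)(C)C)CCC=C | intermediate
8 | (4S,8R)-4,8-bis(TBS-oxy)nonanal | C[C@@H](O[Si](C)(C)C(C)(C)C)CCC[C@H](O[Si](C)(C)C(C)(C)C)CCC=O | intermediate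
9 | acetyltrimethylsilane | CC(=O)[Si](C)(C)C | starting material
10 | lithium aldolate of 8 and 9 (C12 epimers) | C[C@@H](O[Si](C)(C)C(C)(C)C)CCC[C@H](O[Si](C)(C)C(C)(C)C)CCC([O-])CC(=O)[Si](C)(C)C.[Li+] | intermediate
11 | aldol mesylate (C12 epimers) | C[C@@H](O[Si](C)(C)C(C)(C)C)CCC[C@H](O[Si](C)(C)C(C)(C)C)CCC(OS(C)(=O)=O)CC(=O)[Si](C)(C)C | intermediate
12 | (2E,6S,10R)-6,10-bis(TBS-oxy)-1-(trimethylsilyl)undec-2-en-1-one | C[C@@H](O[Si](C)(C)C(C)(C)C)CCC[C@H](O[Si](C)(C)C(C)(C)C)CC/C=C/C(=O)[Si](C)(C)C | intermediate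
13 | (1R,2E,6S,10R)-6,10-bis(TBS-oxy)-1-(trimethylsilyl)undec-2-en-1-ol | C[C@@H](O[Si](C)(C)C(C)(C)C)CCC[C@H](O[Si](C)(C)C(C)(C)C)CC/C=C/[C@H](O)[Si](C)(C)C | intermediate
14 | formic acid | OC=O | starting material
15 | (1R,2E,6S,10R)-6,10-bis(TBS-oxy)-1-(trimethylsilyl)undec-2-en-1-yl formate | C[C@@H](O[Si](C)(C)C(C)(C)C)CCC[C@H](O[Si](C)(C)C(C)(C)C)CC/C=C/[C@H](OC=O)[Si](C)(C)C | intermediate
16 | tetrachloromethane | ClC(Cl)(Cl)Cl | starting material
17 | [(1R,2E,6S,10R)-1-(2,2-dichloroethenyloxy)-6,10-bis(TBS-oxy)undec-2-en-1-yl]trimethylsilane | C[C@@H](O[Si](C)(C)C(C)(C)C)CCC[C@H](O[Si](C)(C)C(C)(C)C)CC/C=C/[C@H](OC=C(Cl)Cl)[Si](C)(C)C | intermediate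
18 | hex-5-ynoic acid | C#CCCCC(=O)O | starting material
19 | paraformaldehyde (as formaldehyde) | C=O | starting material
20 | 7-hydroxyhept-5-ynoic acid | OCC#CCCCC(=O)O | intermediate
21 | methyl 7-hydroxyhept-5-ynoate | OCC#CCCCC(=O)OC | intermediate
22 | methyl 7-(trifluoromethylsulfonyloxy)hept-5-ynoate | COC(=O)CCCC#CCOS(=O)(=O)C(F)(F)F | intermediate
23 | lithium acetylide of the (1R)-1-silylallyl ethynyl ether | C[C@@H](O[Si](C)(C)C(C)(C)C)CCC[C@H](O[Si](C)(C)C(C)(C)C)CC/C=C/[C@H](OC#C[Li])[Si](C)(C)C | intermediate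
24 | methyl 9-{[(1R,2E,6S,10R)-6,10-bis(TBS-oxy)-1-(trimethylsilyl)undec-2-en-1-yl]oxy}nona-5,8-diynoate | C[C@@H](O[Si](C)(C)C(C)(C)C)CCC[C@H](O[Si](C)(C)C(C)(C)C)CC/C=C/[C@H](OC#CCC#CCCCC(=O)OC)[Si](C)(C)C | intermediate
25 | allyl ketene: methyl 8-(oxomethylidene)non-5-ynoate carrying at C9 (C12, S) the (3S,7R)-3,7-bis(TBS-oxy)octyl chain and an (E)-2-(trimethylsilyl)ethenyl group | C[C@@H](O[Si](C)(C)C(C)(C)C)CCC[C@H](O[Si](C)(C)C(C)(C)C)CC[C@@H](/C=C/[Si](C)(C)C)C(=C=O)CC#CCCCC(=O)OC | intermediate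
26 | methyl 7-[(1R,2S)-2-[(3S,7R)-3,7-bis(TBS-oxy)octyl]-5-oxocyclopent-3-en-1-yl]hept-5-ynoate | C[C@@H](O[Si](C)(C)C(C)(C)C)CCC[C@H](O[Si](C)(C)C(C)(C)C)CC[C@H]1C=CC(=O)[C@@H]1CC#CCCCC(=O)OC | intermediate
27 | methyl (5Z)-7-[(1R,2S)-2-[(3S,7R)-3,7-bis(TBS-oxy)octyl]-5-oxocyclopent-3-en-1-yl]hept-5-enoate | C[C@@H](O[Si](C)(C)C(C)(C)C)CCC[C@H](O[Si](C)(C)C(C)(C)C)CC[C@H]1C=CC(=O)[C@@H]1C/C=C\CCCC(=O)OC | intermediate
28 | C11 pinacol boronate of 27 (boron trans to the C12 chain) | C[C@@H](O[Si](C)(C)C(C)(C)C)CCC[C@H](O[Si](C)(C)C(C)(C)C)CC[C@H]1[C@H](B2OC(C)(C)C(C)(C)O2)CC(=O)[C@@H]1C/C=C\CCCC(=O)OC | intermediate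
29 | methyl (5Z)-7-[(1R,2R,3R)-2-[(3S,7R)-3,7-bis(TBS-oxy)octyl]-3-hydroxy-5-oxocyclopentyl]hept-5-enoate | C[C@@H](O[Si](C)(C)C(C)(C)C)CCC[C@H](O[Si](C)(C)C(C)(C)C)CC[C@H]1[C@H](O)CC(=O)[C@@H]1C/C=C\CCCC(=O)OC | intermediate
30 | methyl (5Z)-7-[(1R,2R,3R)-3-hydroxy-2-[(3S,7R)-3,7-dihydroxyoctyl]-5-oxocyclopentyl]hept-5-enoate | C[C@@H](O)CCC[C@H](O)CC[C@H]1[C@H](O)CC(=O)[C@@H]1C/C=C\CCCC(=O)OC | intermediate
31 | (5Z)-7-[(1R,2R,3R)-3-hydroxy-2-[(3S,7R)-3,7-dihydroxyoctyl]-5-oxocyclopentyl]hept-5-enoic acid | C[C@@H](O)CCC[C@H](O)CC[C@H]1[C@H](O)CC(=O)[C@@H]1C/C=C\CCCC(=O)O | target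

**Step count**
Total: 16 steps. Longest linear sequence: 13 steps (steps 1–8, then 12–16).

**Steps most likely to fail**

Step 12. The lithium alkynyl ether may rearrange before it is alkylated. Chirality transfer may be eroded through a transition state with the silyl group axial. The ketene may dimerise or be captured by other pathways instead of closing onto the vinylsilane.

Step 14. Boryl–copper addition may show poor facial selectivity at C11, and the β-hydroxy ketone may suffer β-elimination during oxidation. The fallback sets out from 27 and returns at 29. Nucleophilic epoxidation (H2O2, NaOH, MeOH, −40 °C) should place the oxygen anti to the C12 chain and give the 10,11-epoxy ketone F1. Reductive opening of the α,β-epoxy ketone at C10 (Zn dust, NH4Cl, aqueous MeOH, 0 °C) then gives 29.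

Step 13. Hydrogen may also add to the conjugated ring alkene, or the cis-alkene may be over-reduced. The fallback sets out from 26 and returns at 29, with the enone removed before any hydrogenation. Epoxidation of 26 (H2O2, NaOH, MeOH, −40 °C) gives the alkynyl epoxy ketone F2. Zn/NH4Cl opening gives the 5,6-didehydro β-hydroxy ketone F3. Semi-hydrogenation over Pd/CaCO3 poisoned with Pb(OAc)2 then acts on a substrate with no other reducible alkene and gives 29.

**Further compounds**
F1 | step 14 | 10,11-epoxy ketone of 27 (oxygen anti to the C12 chain) | C[C@@H](O[Si](C)(C)C(C)(C)C)CCC[C@H](O[Si](C)(C)C(C)(C)C)CC[C@H]1[C@@H]2O[C@@H]2C(=O)[C@@H]1C/C=C\CCCC(=O)OC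
F2 | step 13 | 10,11-epoxy ketone of 26 (oxygen anti to the C12 chain) | C[C@@H](O[Si](C)(C)C(C)(C)C)CCC[C@H](O[Si](C)(C)C(C)(C)C)CC[C@H]1[C@@H]2O[C@@H]2C(=O)[C@@H]1CC#CCCCC(=O)OC
F3 | step 13 | methyl 7-[(1R,2R,3R)-2-[(3S,7R)-3,7-bis(TBS-oxy)octyl]-3-hydroxy-5-oxocyclopentyl]hept-5-ynoate | C[C@@H](O[Si](C)(C)C(C)(C)C)CCC[C@H](O[Si](C)(C)C(C)(C)C)CC[C@H]1[C@H](O)CC(=O)[C@@H]1CC#CCCCC(=O)OC
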